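**Strategy.** The route rests on the C3–C4 bond of ring A (C1–C5, C10; labdane numbering). It exploits the quaternary C4, which carries the oxygenated one-carbon branch C19: in the precursor C19 is still a ring atom, lying between C3 and C4 in a trans-fused cycloheptene oxide made from (R)-carvone by double alkylation and ring-closing metathesis. The bulky Lewis acid MeAl(OAr)2 opens the epoxide at C4 and C3 shifts from C19 to C4; this contracts the seven-membered ring to ring A, sets the C4 stereocentre and releases C19 as the axial aldehyde. The C9 side chain follows by methylenation, hydroboration and alkyl–alkyl Suzuki coupling; angelate formation and ester cleavage finish.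

Key step: step 5

Remark: atom labels C1–C20 are those of the labdane skeleton of the target (ring A = C1–C5 and C10; ring B = C5–C10; C18 and C19 on C4; C20 on C10; side chain C11–C16 on C9); β is the face that carries the C20 methyl group, α the opposite face; methyl hydrogen (R)-3-methylglutarate is taken as a purchasable chiral-pool compound.

**Step 1**
Reactants: 1 (R)-(−)-carvone
Product: 2 (5R,6RS)-2,6-dimethyl-5-(prop-1-en-2-yl)cyclohex-2-en-1-one (6-methylcarvone; C6 epimers)
Conditions: LiN(iPr)2, THF, −78 °C; MeI, −78 → 0 °C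
Reagents that add atoms: iodomethane (MeI), CI
Why: Enolate alkylation: kinetic deprotonation at the α' carbon and SN2 methylation of the cross-conjugated lithium enolate should give 2, whose new centre need not be controlled because step 2 planarises it again.

**Step 2**
Reactants: 2 (5R,6RS)-6-methylcarvone; 3 5-iodopent-1-ene
Product: 4 (5S,6S)-2,6-dimethyl-6-(pent-4-en-1-yl)-5-(prop-1-en-2-yl)cyclohex-2-en-1-one
Conditions: LiN(iPr)2, THF, −78 → 0 °C; 3, DMPU, −78 °C → rt
Reagents that add atoms: none
Why: Enolate alkylation: the tetrasubstituted α'-enolate should be alkylated by the primary iodide on the face anti to the neighbouring isopropenyl group, so the pentenyl chain (future C1–C3 and C19) ends trans to C4 and the methyl group (C20) cis, which sets the C10 quaternary centre relative to C5.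

**Step 3**
Reactants: 4 (5S,6S)-2,6-dimethyl-6-(pent-4-en-1-yl)-5-(prop-1-en-2-yl)cyclohex-2-en-1-one
Product: 5 (4aS,9aS)-3,4a,9-trimethyl-1,4a,5,6,7,9a-hexahydro-4H-benzo[7]annulen-4-one (trans-fused; C4=C19 in the seven-membered ring)
Conditions: second-generation Grubbs catalyst RuCl2(=CHPh)(PCy3)(H2IMes) (5 mol %), CH2Cl2 (0.005 M), 40 °C
Reagents that add atoms: none
Why: Ring-closing olefin metathesis between the isopropenyl group and the terminal alkene, held trans-diequatorial on the cyclohexenone, should close the trisubstituted cycloheptene with loss of ethene while the electron-poor enone alkene stays out.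

**Step 4**
Reactants: 5 (4aS,9aS)-3,4a,9-trimethyl-1,4a,5,6,7,9a-hexahydro-4H-benzo[7]annulen-4-one
Product: 7 8β,9β-epoxy-3,4a,9-trimethyl-1,4a,5,6,7,8,9,9a-octahydro-4H-benzo[7]annulen-4-one (β-epoxide; oxygen syn to the 4a-methyl group), via trans-bromohydrin 6 (not isolated)
Conditions: NBS, THF/H2O (4:1), 0 °C; then K2CO3, MeOH, rt
Reagents that add atoms: water, O
Why: Bromohydrin formation and base-induced epoxide closure: the bromonium ion should form on the α face away from the angular methyl group, water opens it at tertiary C4 from the β face (Markovnikov, anti), and K2CO3 closes the epoxide by intramolecular SN2 displacement of the C19 bromide, which puts the oxygen on the β face that a peracid would not reach; the enone alkene is too electron-poor to react with NBS.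

**Step 5**
Reactants: 7 β-epoxide
Product: 8 (1S,4aS,8aS)-1,4a,6-trimethyl-5-oxo-1,2,3,4,4a,5,8,8a-octahydronaphthalene-1-carbaldehyde (formyl group axial and β on C4)
Conditions: MeAl(OAr)2 (MABR; Ar = 4-bromo-2,6-di-tert-butylphenyl; 20 mol %, preformed from Me3Al and ArOH), CH2Cl2, −78 → −20 °C
Reagents that add atoms: none
Why: Coordination of the aluminium Lewis acid to the epoxide oxygen weakens the C4–O bond at the tertiary carbon and, as positive charge builds at C4, the ring bond C3–C19 shifts to C4 on the face opposite the departing oxygen while C19 becomes the aldehyde carbon (Meinwald epoxide–aldehyde rearrangement, a semipinacol 1,2-alkyl shift). The closest known reaction type is the ring contraction of 1-methylcycloalkene oxides to 1-methylcycloalkanecarbaldehydes promoted by MABR or BF3·OEt2. Ring A (C1–C5, C10) is closed by formation of the C3–C4 bond through this suprafacial 1,2-shift, that is by contraction of the seven-membered ring with expulsion of C19, not by an exo or endo cyclisation. C4 is the only new stereocentre and is controlled by the epoxide configuration: migration with inversion at C4 leaves the formyl carbon on the β face where the oxygen was and the methyl group α, and C5 and C10 are untouched so the trans ring fusion is kept. The step needs alkyl shift in preference to hydride shift from C19 and C–O cleavage at C4 only; the tertiary, methyl-bearing C4 secures the regiochemistry, the flexible seven-membered ring lets the C3–C19 bond align with the breaking C4–O bond, the bulky aluminium phenoxide is chosen because it favours alkyl over hydride migration in trisubstituted epoxides, and the hindered enone offers no competing epoxide or enolisable site.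

**Step 6**
Reactants: 8 keto aldehyde
Product: 9 (4aS,5S,8aS)-5-(hydroxymethyl)-2,5,8a-trimethyl-4a,5,6,7,8,8a-hexahydronaphthalen-1(4H)-one
Conditions: NaBH4, EtOH/CH2Cl2, −78 °C
Reagents that add atoms: none
Why: Chemoselective hydride reduction: at low temperature NaBH4 should reduce the unconjugated aldehyde much faster than the hindered, conjugated C9 ketone, and no stereocentre is formed.

**Step 7**
Reactants: 9 hydroxy enone
Product: 10 [(1S,4aS,8aR)-1,4a,6-trimethyl-5-methylidene-1,2,3,4,4a,5,8,8a-octahydronaphthalen-1-yl]methanol (7,9(11)-diene)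
Conditions: Ph3PCH3Br, KOtBu (4 equiv each), toluene, 90 °C
Reagents that add atoms: methylenetriphenylphosphorane (made in the flask from Ph3PCH3Br and KOtBu), C=P(c1ccccc1)(c1ccccc1)c1ccccc1
Why: Wittig methylenation of the hindered C9 ketone with excess ylide at elevated temperature should give the exocyclic diene, the C19 hydroxyl being carried as its potassium alkoxide.

**Step 8**
Reactants: 11 methyl hydrogen (R)-3-methylglutarate
Product: 12 1-tert-butyl 5-methyl (3S)-3-methylpentanedioate
Conditions: isobutene, H2SO4 (cat.), CH2Cl2, −20 °C → rt (sealed vessel)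
Reagents that add atoms: 2-methylpropene (isobutene), CC(C)=C
Why: Acid-catalysed addition of the carboxylic acid to isobutene (tert-butyl ester formation) leaves the methyl ester and the stereocentre untouched and only marks the two termini as different.

**Step 9**
Reactants: 12 1-tert-butyl 5-methyl (3S)-3-methylpentanedioate
Product: 13 (3S)-5-(tert-butoxy)-3-methyl-5-oxopentanoic acid
Conditions: LiOH (1.05 equiv), THF/H2O, 0 °C; then aq. HCl to pH 3
Reagents that add atoms: lithium hydroxide, [Li+].[OH-]
Why: Saponification: hydroxide attacks the unhindered methyl ester while the tert-butyl ester resists acyl substitution, so the free acid ends on the terminus that was the methyl ester, and the stereocentre, β to both carbonyls, cannot epimerise.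

**Step 10**
Reactants: 13 (3S)-5-(tert-butoxy)-3-methyl-5-oxopentanoic acid
Product: 14 tert-butyl (3R)-4-iodo-3-methylbutanoate
Conditions: PhI(OAc)2, I2, cyclohexane, hν (tungsten lamp), reflux
Reagents that add atoms: iodine, II
Why: Suárez iododecarboxylation (Hunsdiecker-type radical decarboxylation): homolysis of the acyl hypoiodite, loss of CO2 and iodine transfer to the primary radical give the iodide, the stereocentre is not the radical carbon and is kept, and this enantiomer maps onto C13 (S) of the target.

**Step 11**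
Reactants: 10 diene alcohol; 14 tert-butyl (3R)-4-iodo-3-methylbutanoate
Product: 16 tert-butyl (3S)-5-[(1S,4aR,5S,8aR)-5-(hydroxymethyl)-2,5,8a-trimethyl-1,4,4a,5,6,7,8,8a-octahydronaphthalen-1-yl]-3-methylpentanoate, via C11 alkylborane 15 (not isolated)
Conditions: 9-BBN-H (2.5 equiv), THF, 0 °C → rt; then 14, Pd(OAc)2 (5 mol %), PCy3 (10 mol %), K3PO4·H2O, THF, rt → 40 °C
Reagents that add atoms: none
Why: Hydroboration then B-alkyl Suzuki–Miyaura coupling: 9-BBN-H should add to the exocyclic C9=C11 bond with boron on C11 and hydrogen delivered to C9 from the α face opposite the axial C10 methyl group (9α-H, side chain β and equatorial), the trisubstituted ring alkene being too hindered to react, and the alkylborane is then joined to the primary iodide under Pd/PCy3 conditions developed for alkyl–alkyl coupling, which brings in C13 unchanged.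

**Step 12**
Reactants: 16 hydroxy tert-butyl ester; 17 angelic acid [(2Z)-2-methylbut-2-enoic acid]
Product: 19 tert-butyl (3S)-3-methyl-5-[(1S,4aR,5S,8aR)-2,5,8a-trimethyl-5-({[(2Z)-2-methylbut-2-enoyl]oxy}methyl)-1,4,4a,5,6,7,8,8a-octahydronaphthalen-1-yl]pentanoate, via angelic mixed anhydride 18 (not isolated)
Conditions: 17, 2,4,6-trichlorobenzoyl chloride, Et3N, toluene, rt; then 16, 80 °C
Reagents that add atoms: none
Why: Yamaguchi-type esterification through the mixed anhydride without a nucleophilic catalyst, a protocol used to acylate hindered alcohols with angelic acid without Z to E isomerisation, in which the alcohol attacks the less hindered angeloyl carbonyl.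

**Step 13**
Reactants: 19 angelate tert-butyl ester
Product: 21 (3S)-3-methyl-5-[(1S,4aR,5S,8aR)-2,5,8a-trimethyl-5-({[(2Z)-2-methylbut-2-enoyl]oxy}methyl)-1,4,4a,5,6,7,8,8a-octahydronaphthalen-1-yl]pentanoic acid (target), via trimethylsilyl ester 20 (not isolated)
Conditions: Me3SiOTf, 2,6-lutidine, CH2Cl2, 0 °C; then aqueous work-up (pH 4 buffer)
Reagents that add atoms: none
Why: Silyl-triflate-mediated cleavage of the tert-butyl ester (loss of isobutene to the silyl ester, hydrolysed on work-up) under buffered, non-nucleophilic conditions should leave the angelate, its Z geometry and the trisubstituted ring alkene untouched.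

**Compound list**

1 | (R)-(−)-carvone, (5R)-2-methyl-5-(prop-1-en-2-yl)cyclohex-2-en-1-one | CC1=CC[C@H](CC1=O)C(C)=C | starting material
2 | (5R,6RS)-2,6-dimethyl-5-(prop-1-en-2-yl)cyclohex-2-en-1-one (C6 epimers) | CC1C(=O)C(C)=CC[C@H]1C(C)=C | intermediate
3 | 5-iodopent-1-ene | C=CCCCI | starting material
4 | (5S,6S)-2,6-dimethyl-6-(pent-4-en-1-yl)-5-(prop-1-en-2-yl)cyclohex-2-en-1-one (pentenyl trans to isopropenyl) | C=CCCC[C@]1(C)C(=O)C(C)=CC[C@H]1C(C)=C | intermediate
5 | (4aS,9aS)-3,4a,9-trimethyl-1,4a,5,6,7,9a-hexahydro-4H-benzo[7]annulen-4-one (trans-fused; 4a-methyl β, 9a-H α) | CC1=CCCC[C@]2(C)C(=O)C(C)=CC[C@@H]12 | intermediate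
6 | 8α-bromo-9β-hydroxy-3,4a,9-trimethyl-1,4a,5,6,7,8,9,9a-octahydro-4H-benzo[7]annulen-4-one (trans-bromohydrin; 4a-methyl β, 9a-H α) | C[C@]1(O)[C@H](Br)CCC[C@]2(C)C(=O)C(C)=CC[C@@H]12 | intermediate
7 | 8β,9β-epoxy-3,4a,9-trimethyl-1,4a,5,6,7,8,9,9a-octahydro-4H-benzo[7]annulen-4-one (oxygen syn to the 4a-methyl group) | C[C@]12O[C@H]1CCC[C@]3(C)C(=O)C(C)=CC[C@@H]23 | intermediate
8 | (1S,4aS,8aS)-1,4a,6-trimethyl-5-oxo-1,2,3,4,4a,5,8,8a-octahydronaphthalene-1-carbaldehyde | O=C[C@@]1(C)CCC[C@]2(C)C(=O)C(C)=CC[C@@H]12 | intermediate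
9 | (4aS,5S,8aS)-5-(hydroxymethyl)-2,5,8a-trimethyl-4a,5,6,7,8,8a-hexahydronaphthalen-1(4H)-one | OC[C@@]1(C)CCC[C@]2(C)C(=O)C(C)=CC[C@@H]12 | intermediate
10 | [(1S,4aS,8aR)-1,4a,6-trimethyl-5-methylidene-1,2,3,4,4a,5,8,8a-octahydronaphthalen-1-yl]methanol | OC[C@@]1(C)CCC[C@]2(C)C(=C)C(C)=CC[C@@H]12 | intermediate
11 | methyl hydrogen (R)-3-methylglutarate, (3R)-5-methoxy-3-methyl-5-oxopentanoic acid | COC(=O)C[C@H](C)CC(=O)O | starting material
12 | 1-tert-butyl 5-methyl (3S)-3-methylpentanedioate | COC(=O)C[C@H](C)CC(=O)OC(C)(C)C | intermediate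
13 | (3S)-5-(tert-butoxy)-3-methyl-5-oxopentanoic acid | OC(=O)C[C@H](C)CC(=O)OC(C)(C)C | intermediate
14 | tert-butyl (3R)-4-iodo-3-methylbutanoate | IC[C@H](C)CC(=O)OC(C)(C)C | intermediate
15 | C11 alkylborane: B-alkyl-9-BBN at C11 (9α-H), C19 hydroxyl carried as its 9-BBN borinate | C1CCC2CCCC1B2OC[C@@]1(C)CCC[C@]2(C)[C@@H](CB3C4CCCC3CCC4)C(C)=CC[C@@H]12 | intermediate
16 | tert-butyl (3S)-5-[(1S,4aR,5S,8aR)-5-(hydroxymethyl)-2,5,8a-trimethyl-1,4,4a,5,6,7,8,8a-octahydronaphthalen-1-yl]-3-methylpentanoate | OC[C@@]1(C)CCC[C@]2(C)[C@@H](CC[C@H](C)CC(=O)OC(C)(C)C)C(C)=CC[C@@H]12 | intermediate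
17 | angelic acid, (2Z)-2-methylbut-2-enoic acid | C/C=C(/C)C(=O)O | starting material
18 | (2Z)-2-methylbut-2-enoic 2,4,6-trichlorobenzoic anhydride | C/C=C(/C)C(=O)OC(=O)c1c(Cl)cc(Cl)cc1Cl | intermediate
19 | tert-butyl (3S)-3-methyl-5-[(1S,4aR,5S,8aR)-2,5,8a-trimethyl-5-({[(2Z)-2-methylbut-2-enoyl]oxy}methyl)-1,4,4a,5,6,7,8,8a-octahydronaphthalen-1-yl]pentanoate | C/C=C(/C)C(=O)OC[C@@]1(C)CCC[C@]2(C)[C@@H](CC[C@H](C)CC(=O)OC(C)(C)C)C(C)=CC[C@@H]12 | intermediate
20 | trimethylsilyl ester of the target acid | C/C=C(/C)C(=O)OC[C@@]1(C)CCC[C@]2(C)[C@@H](CC[C@H](C)CC(=O)O[Si](C)(C)C)C(C)=CC[C@@H]12 | intermediate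
21 | (3S)-3-methyl-5-[(1S,4aR,5S,8aR)-2,5,8a-trimethyl-5-({[(2Z)-2-methylbut-2-enoyl]oxy}methyl)-1,4,4a,5,6,7,8,8a-octahydronaphthalen-1-yl]pentanoic acid | C/C=C(/C)C(=O)OC[C@@]1(C)CCC[C@]2(C)[C@@H](CC[C@H](C)CC(=O)O)C(C)=CC[C@@H]12 | target

**Step count.** Total: 13 steps. Longest linear sequence: 10 steps (steps 1–7 and 11–13); steps 8–10 make the side-chain iodide.

**Steps most likely to fail**

Step 5. The 1,2-hydride shift from C19 may outrun the shift of C3 and give the seven-membered ketone, or the C4–O bond may ionise fully so that the shift is no longer tied to the epoxide configuration. The fallback sets out from 5 and comes back at 9; it makes the same seven-to-six contraction as a Favorskii rearrangement, in which no hydride can compete. mCPBA (NaHCO3, CH2Cl2, 0 °C) should epoxidise 5 on the open α face to the α-epoxide F1. HCl in Et2O should open it at tertiary C4 with inversion to the trans-chlorohydrin F2 (chlorine β on C4). Dess–Martin periodinane oxidises the C19 alcohol to the α-chloro ketone F3. NaOMe suspended in Et2O should then give the ring-contracted methyl ester F4: the C3 enolate displaces chloride at C4 with inversion (cyclopropanone), methoxide opens the cyclopropanone toward the less substituted C3 carbanion, and the ester carbon C19 ends β on the new ring A. LiAlH4 reduces ester and enone to the diol F5, and MnO2 re-oxidises only the allylic C9 alcohol to 9.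

Step 11. Both coupling partners are β-branched, so transmetalation and oxidative addition may be slow and β-hydride elimination or protodeboronation may take over. The fallback sets out from 10 and comes back at 16; it replaces cross-coupling by sulfone alkylation. Hydroboration of 10 with 9-BBN-H and oxidation (NaOH, H2O2) should give the 11,19-diol F6. I2, PPh3 and imidazole should convert the less hindered C11 hydroxyl to the C11 iodide F7 while the axial neopentyl C19 hydroxyl stays. PhSO2Na in DMF gives the C11 phenyl sulfone F8. Its dianion (n-BuLi, THF/DMPU, −78 °C) is alkylated by 14 to the alkylated sulfone F9, and Na(Hg), Na2HPO4, MeOH removes the sulfonyl group to give 16.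

Step 12. Acylation of the axial neopentyl C19 alcohol may be so slow that the angeloyl unit isomerises from Z to E (tiglate) before the ester forms. The fallback sets out from 16 and comes back at 19; it makes the Z double bond after the ester bond. 16 is esterified with 2-[bis(2,2,2-trifluoroethoxy)phosphoryl]propanoic acid (DCC, DMAP, CH2Cl2) to the phosphonopropanoate ester F10. Still–Gennari olefination (KN(SiMe3)2, 18-crown-6, THF, −78 °C; acetaldehyde) should then build the Z-configured 2-methylbut-2-enoate and give 19.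

**Further compounds**

F1 | step 5 | 8α,9α-epoxy-3,4a,9-trimethyl-1,4a,5,6,7,8,9,9a-octahydro-4H-benzo[7]annulen-4-one (α-epoxide of 5) | C[C@@]12O[C@@H]1CCC[C@]3(C)C(=O)C(C)=CC[C@@H]23
F2 | step 5 | 9β-chloro-8α-hydroxy-3,4a,9-trimethyl-1,4a,5,6,7,8,9,9a-octahydro-4H-benzo[7]annulen-4-one (trans-chlorohydrin) | C[C@]1(Cl)[C@H](O)CCC[C@]2(C)C(=O)C(C)=CC[C@@H]12
F3 | step 5 | 9β-chloro-3,4a,9-trimethyl-4a,5,6,7,9,9a-hexahydro-1H-benzo[7]annulene-4,8-dione (α-chloro ketone) | C[C@]1(Cl)C(=O)CCC[C@]2(C)C(=O)C(C)=CC[C@@H]12
F4 | step 5 | methyl (1S,4aS,8aR)-1,4a,6-trimethyl-5-oxo-1,2,3,4,4a,5,8,8a-octahydronaphthalene-1-carboxylate (ester β on C4) | COC(=O)[C@@]1(C)CCC[C@]2(C)C(=O)C(C)=CC[C@@H]12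
F5 | step 5 | (4aS,5S,8aS)-5-(hydroxymethyl)-2,5,8a-trimethyl-1,4,4a,5,6,7,8,8a-octahydronaphthalen-1-ol (C9 carbinol epimers) | OC[C@@]1(C)CCC[C@]2(C)C(O)C(C)=CC[C@@H]12
F6 | step 11 | 11,19-diol: [(1S,4aR,5S,8aS)-5-(hydroxymethyl)-2,5,8a-trimethyl-1,4,4a,5,6,7,8,8a-octahydronaphthalen-1-yl]methanol (9α-H) | OC[C@@]1(C)CCC[C@]2(C)[C@@H](CO)C(C)=CC[C@@H]12
F7 | step 11 | C11 iodide: [(1S,4aS,5S,8aR)-5-(iodomethyl)-1,4a,6-trimethyl-1,2,3,4,4a,5,8,8a-octahydronaphthalen-1-yl]methanol | OC[C@@]1(C)CCC[C@]2(C)[C@@H](CI)C(C)=CC[C@@H]12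
F8 | step 11 | C11 phenyl sulfone: F7 with PhSO2 in place of iodine | OC[C@@]1(C)CCC[C@]2(C)[C@@H](CS(=O)(=O)c3ccccc3)C(C)=CC[C@@H]12
F9 | step 11 | alkylated sulfone: 16 bearing PhSO2 on C11 (C11 epimers) | OC[C@@]1(C)CCC[C@]2(C)[C@@H](C(C[C@H](C)CC(=O)OC(C)(C)C)S(=O)(=O)c3ccccc3)C(C)=CC[C@@H]12
F10 | step 12 | phosphonopropanoate ester: 16 acylated on the C19 oxygen by 2-[bis(2,2,2-trifluoroethoxy)phosphoryl]propanoyl (epimers at the phosphonate carbon) | CC(C(=O)OC[C@@]1(C)CCC[C@]2(C)[C@@H](CC[C@H](C)CC(=O)OC(C)(C)C)C(C)=CC[C@@H]12)P(=O)(OCC(F)(F)F)OCC(F)(F)F
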